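The six-membered ring is opened at the bond between the methylidene-bearing carbon C4 and the ring-fusion carbon C3a (octahydroinden-2-one numbering). The route exploits the fact that the exocyclic C4=CH2 is the footprint of a terminal alkyne and C3a, β to the C2 ketone, that of an enal β-carbon. One nickel-catalysed reductive alkyne–enal cyclization of an acyclic non-2-en-8-ynal therefore forms C4–C3a, closes the cyclohexane through a chair that fixes the trans ring fusion, and delivers the methylene group and a masked C2 carbonyl. The precursor carries three stereocentres from an organocatalytic Michael addition and a catalyst-controlled propargylation. A carbene-catalysed acyloin closure then builds the cyclopentanone; C5 is oxygenated last.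

Key step: step 8

Remark: bicyclic compounds are numbered as octahydro-2H-inden-2-ones (C1 carbinol carbon, C2 ketone, C3a/C7a ring fusion, C4 methylidene carbon, C5 and C6 oxygenated carbons, C7 isopropyl carbon). (E)-3,3-Dimethoxy-1-nitroprop-1-ene is assumed not to be a stock chemical and is made in steps 1 and 2.

Step 1
Reactants: 1 nitromethane; 2 2,2-dimethoxyacetaldehyde
Product: 3 3,3-dimethoxy-1-nitropropan-2-ol (racemic)
Conditions: K2CO3 (10 mol%), MeOH/H2O, 0 °C to rt; aldehyde used as its 60% aqueous solution
Reagents that add atoms: none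
Why: Henry (nitroaldol) reaction of the nitronate with the unhindered, non-enolizable aldehyde should give the β-nitro alcohol; its carbinol centre disappears in step 2, so it is made racemic.

Step 2
Reactants: 3 3,3-dimethoxy-1-nitropropan-2-ol
Product: 5 (E)-3,3-dimethoxy-1-nitroprop-1-ene, via mesylate 4 (not isolated)
Conditions: MsCl, Et3N (2.2 equiv), CH2Cl2, −20 °C to 0 °C
Reagents that add atoms: none
Why: O-mesylation followed by E1cB elimination (dehydration of a Henry adduct) should give the conjugated nitroalkene as the thermodynamically favoured E isomer.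

Step 3
Reactants: 5 (E)-3,3-dimethoxy-1-nitroprop-1-ene; 6 3-methylbutanal
Product: 7 (2S,3S)-4,4-dimethoxy-3-(nitromethyl)-2-(propan-2-yl)butanal
Conditions: (R)-α,α-diphenylprolinol trimethylsilyl ether (10 mol%), 4-nitrophenol (10 mol%), toluene, 0 °C, aldehyde in slight excess
Reagents that add atoms: none
Why: enamine-catalysed asymmetric Michael addition of an aldehyde to a nitroalkene, a pure addition in which every atom of both partners ends up in the product and in which the E-enamine, shielded on one face by the diphenyl(silyloxy)methyl group, should add through the acyclic synclinal transition state to give the syn adduct, so that both stereocentres (future C7 and C7a) are set under catalyst control.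

Step 4
Reactants: 7 (2S,3S)-4,4-dimethoxy-3-(nitromethyl)-2-(propan-2-yl)butanal; 8 allenylboronic acid pinacol ester
Product: 9 (4R,5S,6S)-7,7-dimethoxy-6-(nitromethyl)-5-(propan-2-yl)hept-1-yn-4-ol
Conditions: (R)-TRIP [(R)-3,3'-bis(2,4,6-triisopropylphenyl)-1,1'-binaphthyl-2,2'-diyl hydrogen phosphate] (5 mol%), 4 Å molecular sieves, toluene, −20 °C; aqueous work-up
Reagents that add atoms: none
Why: chiral phosphoric acid-catalysed propargylation (SE2' transfer from the allenylboronate through a six-membered chair transition state), in which the (R)-acid is expected, by analogy with simple aldehydes, to direct attack to the Re face of the aldehyde and so set the new carbinol centre (future C6) as R, overriding the weak bias of the α-stereocentre.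

Step 5
Reactants: 9 (4R,5S,6S)-7,7-dimethoxy-6-(nitromethyl)-5-(propan-2-yl)hept-1-yn-4-ol
Product: 10 tert-butyl{[(4R,5S,6S)-7,7-dimethoxy-6-(nitromethyl)-5-(propan-2-yl)hept-1-yn-4-yl]oxy}dimethylsilane
Conditions: TBSCl, imidazole, DMAP (cat.), DMF, 40 °C
Reagents that add atoms: tert-butyldimethylsilyl chloride, CC(C)(C)[Si](C)(C)Cl
Why: silylation of the hindered secondary alcohol under nucleophilic catalysis should proceed without touching the stereocentres; the chloride/imidazole system is chosen because a silyl triflate could ionize the dimethyl acetal.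

Step 6
Reactants: 10 tert-butyl{[(4R,5S,6S)-7,7-dimethoxy-6-(nitromethyl)-5-(propan-2-yl)hept-1-yn-4-yl]oxy}dimethylsilane
Product: 12 (2S,3S,4R)-4-[(tert-butyldimethylsilyl)oxy]-2-(dimethoxymethyl)-3-(propan-2-yl)hept-6-ynal, via potassium nitronate 11 (not isolated)
Conditions: KOtBu (1.05 equiv), THF, 0 °C; then dimethyldioxirane (acetone solution), −20 °C
Reagents that add atoms: dimethyldioxirane, CC1(C)OO1
Why: oxidative Nef reaction, in which the nitronate is oxidized at carbon and collapses to the aldehyde with loss of nitrite under non-acidic conditions that should spare the acetal, the silyl ether and the alkyne; the aldehyde is used at once to avoid epimerization or loss of methanol at its α-carbon.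

Step 7
Reactants: 12 (2S,3S,4R)-4-[(tert-butyldimethylsilyl)oxy]-2-(dimethoxymethyl)-3-(propan-2-yl)hept-6-ynal; 13 (triphenylphosphoranylidene)acetaldehyde
Product: 14 (2E,4R,5S,6R)-6-[(tert-butyldimethylsilyl)oxy]-4-(dimethoxymethyl)-5-(propan-2-yl)non-2-en-8-ynal
Conditions: toluene, 50 °C
Reagents that add atoms: none
Why: Wittig olefination with the stabilized formylmethylene ylide should give the E-enal under neutral conditions that do not epimerize the α-stereocentre.

Step 8
Reactants: 14 (2E,4R,5S,6R)-6-[(tert-butyldimethylsilyl)oxy]-4-(dimethoxymethyl)-5-(propan-2-yl)non-2-en-8-ynal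
Product: 16 (1R,2S,3R,6R)-3-[(tert-butyldimethylsilyl)oxy]-5-methylidene-6-(2-oxoethyl)-2-(propan-2-yl)cyclohexane-1-carbaldehyde, via enol silane 15 (not isolated)
Conditions: Ni(cod)2 (10 mol%), PCy3 (20 mol%), Et3SiH (3 equiv), THF, 45 °C, slow addition of 14; then p-TsOH·H2O (0.2 equiv), acetone/H2O (10:1), rt
Reagents that add atoms: water, O
Why: Zerovalent nickel should bind the alkyne and the s-cis enal and undergo oxidative cyclization to a seven-membered oxanickelacycle (nickel O-enolate), forming the bond between the internal alkyne carbon (C4 of the final indenone) and the enal β-carbon (C3a); σ-bond metathesis with Et3SiH then silylates the enolate oxygen, C–H reductive elimination from the alkenylnickel hydride releases the exocyclic methylene, and the acid work-up hydrolyses the Z-enol silane and the dimethyl acetal to dialdehyde 16. The closest known reaction type is the nickel-catalysed reductive coupling and cyclization of alkynes with enals and enones using silanes or organozincs. The cyclohexane is closed in a 6-exo mode at both π systems (6-exo-dig at the alkyne, 6-exo-trig at the enal). The single new stereocentre (C6 of 16, C3a of the target) is controlled by a chair-like transition state in which CH(OMe)2, isopropyl and the enal side chain are equatorial and only OTBS is axial, which places the new side chain trans to the neighbouring dimethoxymethyl group and so fixes the trans ring fusion. The step needs chemoselective intramolecular coupling over alkyne oligomerization and hydrosilylation, which the 1,7-disposition of the two π systems, slow addition and the bulky monodentate phosphine should secure.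

Step 9
Reactants: 16 (1R,2S,3R,6R)-3-[(tert-butyldimethylsilyl)oxy]-5-methylidene-6-(2-oxoethyl)-2-(propan-2-yl)cyclohexane-1-carbaldehyde
Product: 17 (1R,3aR,6R,7S,7aR)-6-[(tert-butyldimethylsilyl)oxy]-1-hydroxy-4-methylidene-7-(propan-2-yl)octahydro-2H-inden-2-one
Conditions: 3-benzyl-5-(2-hydroxyethyl)-4-methylthiazolium chloride (20 mol%), Et3N (1 equiv), 1,4-dioxane, 70 °C
Reagents that add atoms: none
Why: carbene-catalysed intramolecular acyloin (benzoin) condensation, in which the thiazol-2-ylidene should add to the unhindered CH2CHO group to give the acyl-anion equivalent that attacks the neighbouring ring aldehyde 5-exo-trig, placing the ketone at C2; the epimerizable C1 carbinol centre should settle under the basic conditions as the isomer with OH trans to C7 (1R), and no aldol pathway competes because either enolate could only close a four-membered ring.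

Step 10
Reactants: 17 (1R,3aR,6R,7S,7aR)-6-[(tert-butyldimethylsilyl)oxy]-1-hydroxy-4-methylidene-7-(propan-2-yl)octahydro-2H-inden-2-one
Product: 18 (1R,3aR,6R,7S,7aR)-6-[(tert-butyldimethylsilyl)oxy]-4-methylidene-2-oxo-7-(propan-2-yl)octahydro-1H-inden-1-yl acetate
Conditions: Ac2O, pyridine, DMAP (cat.), CH2Cl2, 0 °C to rt
Reagents that add atoms: acetic anhydride, CC(=O)OC(C)=O
Why: acylation of the secondary α-ketol under nucleophilic catalysis should give the acetate, which keeps the thermodynamically preferred 1R configuration (acetoxy trans to C7) at the only epimerizable centre.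

Step 11
Reactants: 18 (1R,3aR,6R,7S,7aR)-6-[(tert-butyldimethylsilyl)oxy]-4-methylidene-2-oxo-7-(propan-2-yl)octahydro-1H-inden-1-yl acetate
Product: 19 (1R,3aR,5S,6S,7S,7aR)-6-[(tert-butyldimethylsilyl)oxy]-5-hydroxy-4-methylidene-2-oxo-7-(propan-2-yl)octahydro-1H-inden-1-yl acetate
Conditions: SeO2 (30 mol%), t-BuOOH (3 equiv, in decane), CH2Cl2, 0 °C to rt
Reagents that add atoms: selenium dioxide, O=[Se]=O; tert-butyl hydroperoxide, CC(C)(C)OO
Why: Riley allylic oxidation (ene reaction of SeO2 at the methylidene carbon with removal of the axial 5β-hydrogen, then [2,3]-sigmatropic shift of the allylseleninic acid), which should attack the ring CH2 in preference to the ring-fusion CH and deliver oxygen axially to the β face of C5, anti to the axial 6α-silyloxy group, giving the 5S alcohol with the methylene group restored.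

Step 12
Reactants: 19 (1R,3aR,5S,6S,7S,7aR)-6-[(tert-butyldimethylsilyl)oxy]-5-hydroxy-4-methylidene-2-oxo-7-(propan-2-yl)octahydro-1H-inden-1-yl acetate; 20 angelic acid [(2Z)-2-methylbut-2-enoic acid]
Product: 22 (1R,3aR,5S,6S,7S,7aR)-1-(acetyloxy)-6-[(tert-butyldimethylsilyl)oxy]-4-methylidene-2-oxo-7-(propan-2-yl)octahydro-1H-inden-5-yl (2Z)-2-methylbut-2-enoate, via mixed anhydride 21 (not isolated)
Conditions: 20 (1.5 equiv), 2,4,6-trichlorobenzoyl chloride (1.5 equiv), Et3N (3 equiv), toluene, rt; then 19, 80 °C
Reagents that add atoms: none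
Why: Yamaguchi-type esterification through the mixed 2,4,6-trichlorobenzoic anhydride run without nucleophilic catalyst, in which the alcohol should attack the less hindered angeloyl carbonyl with retention at C5 and without Z-to-E isomerization to the tiglate.

Step 13
Reactants: 22 (1R,3aR,5S,6S,7S,7aR)-1-(acetyloxy)-6-[(tert-butyldimethylsilyl)oxy]-4-methylidene-2-oxo-7-(propan-2-yl)octahydro-1H-inden-5-yl (2Z)-2-methylbut-2-enoate
Product: 23 (1R,3aR,5S,6S,7S,7aR)-1-(acetyloxy)-6-hydroxy-4-methylidene-2-oxo-7-(propan-2-yl)octahydro-1H-inden-5-yl (2Z)-2-methylbut-2-enoate (CNP0317011.1)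
Conditions: HF·pyridine, pyridine, THF, 0 °C to rt
Reagents that add atoms: none
Why: fluoride-mediated cleavage of the silyl ether under buffered conditions should leave both esters, the α-acetoxy ketone and the allylic system intact, and the trans-diaxial arrangement of the C5 ester and the C6 hydroxyl disfavours acyl migration.

Compound list
1 | nitromethane | C[N+](=O)[O-] | starting material
2 | 2,2-dimethoxyacetaldehyde | COC(OC)C=O | starting material
3 | 3,3-dimethoxy-1-nitropropan-2-ol (racemic) | COC(OC)C(O)C[N+](=O)[O-] | intermediate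
4 | 3,3-dimethoxy-1-nitropropan-2-yl methanesulfonate (racemic, formed in situ) | COC(OC)C(OS(C)(=O)=O)C[N+](=O)[O-] | intermediate
5 | (E)-3,3-dimethoxy-1-nitroprop-1-ene | COC(OC)/C=C/[N+](=O)[O-] | intermediate
6 | 3-methylbutanal | CC(C)CC=O | starting material
7 | (2S,3S)-4,4-dimethoxy-3-(nitromethyl)-2-(propan-2-yl)butanal | O=C[C@@H](C(C)C)[C@H](C(OC)OC)C[N+](=O)[O-] | intermediate
8 | allenylboronic acid pinacol ester [4,4,5,5-tetramethyl-2-(propa-1,2-dien-1-yl)-1,3,2-dioxaborolane] | C=C=CB1OC(C)(C)C(C)(C)O1 | starting material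
9 | (4R,5S,6S)-7,7-dimethoxy-6-(nitromethyl)-5-(propan-2-yl)hept-1-yn-4-ol | C#CC[C@@H](O)[C@@H](C(C)C)[C@H](C(OC)OC)C[N+](=O)[O-] | intermediate
10 | tert-butyl{[(4R,5S,6S)-7,7-dimethoxy-6-(nitromethyl)-5-(propan-2-yl)hept-1-yn-4-yl]oxy}dimethylsilane | C#CC[C@@H](O[Si](C)(C)C(C)(C)C)[C@@H](C(C)C)[C@H](C(OC)OC)C[N+](=O)[O-] | intermediate
11 | potassium nitronate of 10 (aci-nitro salt at the former CH2NO2 carbon, formed in situ) | C#CC[C@@H](O[Si](C)(C)C(C)(C)C)[C@@H](C(C)C)[C@H](C(OC)OC)C=[N+]([O-])[O-].[K+] | intermediate
12 | (2S,3S,4R)-4-[(tert-butyldimethylsilyl)oxy]-2-(dimethoxymethyl)-3-(propan-2-yl)hept-6-ynal | C#CC[C@@H](O[Si](C)(C)C(C)(C)C)[C@@H](C(C)C)[C@H](C(OC)OC)C=O | intermediate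
13 | (triphenylphosphoranylidene)acetaldehyde | O=CC=P(c1ccccc1)(c1ccccc1)c1ccccc1 | starting material
14 | (2E,4R,5S,6R)-6-[(tert-butyldimethylsilyl)oxy]-4-(dimethoxymethyl)-5-(propan-2-yl)non-2-en-8-ynal | C#CC[C@@H](O[Si](C)(C)C(C)(C)C)[C@@H](C(C)C)[C@H](C(OC)OC)/C=C/C=O | intermediate
15 | triethyl{[(1Z)-2-{(1R,2R,3S,4R)-4-[(tert-butyldimethylsilyl)oxy]-2-(dimethoxymethyl)-6-methylidene-3-(propan-2-yl)cyclohexyl}ethenyl]oxy}silane (formed in situ) | C=C1C[C@@H](O[Si](C)(C)C(C)(C)C)[C@@H](C(C)C)[C@H](C(OC)OC)[C@H]1/C=C\O[Si](CC)(CC)CC | intermediate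
16 | (1R,2S,3R,6R)-3-[(tert-butyldimethylsilyl)oxy]-5-methylidene-6-(2-oxoethyl)-2-(propan-2-yl)cyclohexane-1-carbaldehyde | C=C1C[C@@H](O[Si](C)(C)C(C)(C)C)[C@@H](C(C)C)[C@H](C=O)[C@H]1CC=O | intermediate
17 | (1R,3aR,6R,7S,7aR)-6-[(tert-butyldimethylsilyl)oxy]-1-hydroxy-4-methylidene-7-(propan-2-yl)octahydro-2H-inden-2-one | C=C1[C@@H]2CC(=O)[C@H](O)[C@H]2[C@H](C(C)C)[C@H](O[Si](C)(C)C(C)(C)C)C1 | intermediate
18 | (1R,3aR,6R,7S,7aR)-6-[(tert-butyldimethylsilyl)oxy]-4-methylidene-2-oxo-7-(propan-2-yl)octahydro-1H-inden-1-yl acetate | C=C1[C@@H]2CC(=O)[C@H](OC(C)=O)[C@H]2[C@H](C(C)C)[C@H](O[Si](C)(C)C(C)(C)C)C1 | intermediate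
19 | (1R,3aR,5S,6S,7S,7aR)-6-[(tert-butyldimethylsilyl)oxy]-5-hydroxy-4-methylidene-2-oxo-7-(propan-2-yl)octahydro-1H-inden-1-yl acetate | C=C1[C@@H]2CC(=O)[C@H](OC(C)=O)[C@H]2[C@H](C(C)C)[C@H](O[Si](C)(C)C(C)(C)C)[C@H]1O | intermediate
20 | angelic acid [(2Z)-2-methylbut-2-enoic acid] | C/C=C(/C)C(=O)O | starting material
21 | (2Z)-2-methylbut-2-enoic 2,4,6-trichlorobenzoic anhydride (formed in situ) | C/C=C(/C)C(=O)OC(=O)c1c(Cl)cc(Cl)cc1Cl | intermediate
22 | (1R,3aR,5S,6S,7S,7aR)-1-(acetyloxy)-6-[(tert-butyldimethylsilyl)oxy]-4-methylidene-2-oxo-7-(propan-2-yl)octahydro-1H-inden-5-yl (2Z)-2-methylbut-2-enoate | C=C1[C@@H]2CC(=O)[C@H](OC(C)=O)[C@H]2[C@H](C(C)C)[C@H](O[Si](C)(C)C(C)(C)C)[C@H]1OC(=O)/C(C)=C\C | intermediate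
23 | (1R,3aR,5S,6S,7S,7aR)-1-(acetyloxy)-6-hydroxy-4-methylidene-2-oxo-7-(propan-2-yl)octahydro-1H-inden-5-yl (2Z)-2-methylbut-2-enoate (CNP0317011.1) | C=C1[C@@H]2CC(=O)[C@H](OC(C)=O)[C@H]2[C@H](C(C)C)[C@H](O)[C@H]1OC(=O)/C(C)=C\C | target

Total step count: 13
Longest linear sequence: 13 steps (from 1 and 2 to 23; compounds 6, 8, 13 and 20 are purchased)

Steps most likely to fail

Step 8 (key cyclization). What may go wrong is oligomerization or hydrosilylation of the terminal alkyne at zerovalent nickel outrunning the slower six-membered oxidative cyclization. The fallback sets out from 14 and comes back at 16, and replaces the organometallic ring closure by a radical one. Bu3SnH and AIBN in benzene at 80 °C under high dilution should add a stannyl radical to the alkyne terminus. The vinyl radical should then close 6-exo-trig onto the enal β-carbon through the same chair, and the α-formyl radical is reduced by the tin hydride. This should give 2-[(1R,2R,3S,4R)-4-[(tert-butyldimethylsilyl)oxy]-2-(dimethoxymethyl)-3-(propan-2-yl)-6-[(tributylstannyl)methylidene]cyclohexyl]acetaldehyde F1 as an E/Z mixture. Aqueous HCl in THF at 0 °C should then effect protodestannylation to the methylene group and hydrolysis of the acetal, giving 16.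

Step 9 (acyloin closure). What may go wrong is formation of the acyl-anion equivalent at the hindered ring aldehyde, or reversible transposition of the ketol, so that the ketone ends up next to the ring fusion; intermolecular aldol oligomerization of the dialdehyde is a further risk. The fallback sets out from 15 and comes back at 17, and fixes the regiochemistry by differentiating the two carbonyl carbons before ring closure. The enol silane in the step 8 mixture is cleaved with K2CO3 in MeOH at 0 °C with the acetal left intact, which should give 2-[(1R,2R,3S,4R)-4-[(tert-butyldimethylsilyl)oxy]-2-(dimethoxymethyl)-6-methylidene-3-(propan-2-yl)cyclohexyl]acetaldehyde F2. I2 in aqueous NH3/THF should then convert the free aldehyde into 2-[(1R,2R,3S,4R)-4-[(tert-butyldimethylsilyl)oxy]-2-(dimethoxymethyl)-6-methylidene-3-(propan-2-yl)cyclohexyl]acetonitrile F3. p-TsOH·H2O in wet acetone should unmask the ring aldehyde to give (1R,2S,3R,6R)-3-[(tert-butyldimethylsilyl)oxy]-6-(cyanomethyl)-5-methylidene-2-(propan-2-yl)cyclohexane-1-carbaldehyde F4. SmI2 with t-BuOH in THF (divalent samarium, reductive ketyl–nitrile coupling, 5-exo-dig) should give the α-hydroxy imine, which is hydrolysed on aqueous NH4Cl work-up to ketol 17; brief exposure to Et3N equilibrates C1.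

Step 11 (allylic oxidation). What may go wrong is poor facial selectivity in the [2,3] shift, so that part of the oxygen is delivered to the α face of C5, together with over-oxidation to the enone at longer reaction times. The fallback sets out from 18 and comes back at 22, and sets C5 by substitution with inversion instead of by acyl transfer with retention. The oxidation is stopped at partial conversion and the equatorial epimer (1R,3aR,5R,6S,7S,7aR)-6-[(tert-butyldimethylsilyl)oxy]-5-hydroxy-4-methylidene-2-oxo-7-(propan-2-yl)octahydro-1H-inden-1-yl acetate F5 is separated from 19. F5 is then esterified with angelic acid 20 under Mitsunobu conditions (PPh3, DIAD, toluene, 0 °C), which should install the angelate at C5 with inversion and give 22 directly, so that both C5 epimers converge on 22.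

Further compounds
F1 | step 8 | 2-[(1R,2R,3S,4R)-4-[(tert-butyldimethylsilyl)oxy]-2-(dimethoxymethyl)-3-(propan-2-yl)-6-[(tributylstannyl)methylidene]cyclohexyl]acetaldehyde (E/Z mixture) | CCCC[Sn](CCCC)(CCCC)C=C1C[C@@H](O[Si](C)(C)C(C)(C)C)[C@@H](C(C)C)[C@H](C(OC)OC)[C@H]1CC=O
F2 | step 9 | 2-[(1R,2R,3S,4R)-4-[(tert-butyldimethylsilyl)oxy]-2-(dimethoxymethyl)-6-methylidene-3-(propan-2-yl)cyclohexyl]acetaldehyde | C=C1C[C@@H](O[Si](C)(C)C(C)(C)C)[C@@H](C(C)C)[C@H](C(OC)OC)[C@H]1CC=O
F3 | step 9 | 2-[(1R,2R,3S,4R)-4-[(tert-butyldimethylsilyl)oxy]-2-(dimethoxymethyl)-6-methylidene-3-(propan-2-yl)cyclohexyl]acetonitrile | C=C1C[C@@H](O[Si](C)(C)C(C)(C)C)[C@@H](C(C)C)[C@H](C(OC)OC)[C@H]1CC#N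
F4 | step 9 | (1R,2S,3R,6R)-3-[(tert-butyldimethylsilyl)oxy]-6-(cyanomethyl)-5-methylidene-2-(propan-2-yl)cyclohexane-1-carbaldehyde | C=C1C[C@@H](O[Si](C)(C)C(C)(C)C)[C@@H](C(C)C)[C@H](C=O)[C@H]1CC#N
F5 | step 11 | (1R,3aR,5R,6S,7S,7aR)-6-[(tert-butyldimethylsilyl)oxy]-5-hydroxy-4-methylidene-2-oxo-7-(propan-2-yl)octahydro-1H-inden-1-yl acetate | C=C1[C@@H]2CC(=O)[C@H](OC(C)=O)[C@H]2[C@H](C(C)C)[C@H](O[Si](C)(C)C(C)(C)C)[C@@H]1O
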